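**Retrosynthetic overview**
- The strategy rests on C2, the only stereocentre: it is the benzylic carbon of pyranone ring C, β to the C4 ketone and attached to catechol ring B. Cutting C2–C1′ leaves a flat 8-substituted 7-methoxychromone and a 3,4-dioxygenated arylboronic acid, joined by catalytic asymmetric 1,4-arylation.
- Ring A is bought as 2,4-dihydroxyacetophenone. The C8 carbon chain is introduced as an allyl group by O-allylation and aromatic Claisen shift to the carbon between the two oxygens, and ring C is closed by enaminone cyclisation.
- The side chain is completed on the chromone by cross metathesis with methacrolein (E-trisubstituted alkene), 1,2-reduction and silylation.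
- Ring B is attached last, and a buffered fluoride treatment frees the three hydroxyls without opening ring C.

Key step: step 11

Remark on the chemistry: the (R) antipode of the pyridine–oxazoline ligand is assigned by analogy with the sense of induction on cyclic enones. The configuration of the coupled flavanone is to be checked on the first run, and the (S) ligand is used instead if the sense proves opposite.

**Route**

Step 1
Reactants: 1 resacetophenone (2,4-dihydroxyacetophenone); 2 allyl bromide
Product: 3 mono-allyl ether (4-allyloxy-2-hydroxyacetophenone)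
Conditions: K2CO3 (1.2 equiv), acetone, reflux
Reagents that add atoms: none
Why: Williamson etherification; the 2-OH is locked in a hydrogen bond to the acetyl carbonyl, so the weak base should alkylate only the free 4-OH.

Step 2
Reactants: 3 mono-allyl ether (4-allyloxy-2-hydroxyacetophenone)
Product: 5 C-allyl resacetophenone (3-allyl-2,4-dihydroxyacetophenone), via ortho-dienone 4 (not isolated)
Conditions: N,N-diethylaniline, 200–210 °C, N2
Reagents that add atoms: none
Why: Aromatic Claisen rearrangement ([3,3]-sigmatropic shift, then tautomerisation); in chelated ortho-hydroxyacetophenones the C3–C4 bond has the higher double-bond character, so migration should go mainly to C3, between the two oxygens.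

Step 3
Reactants: 5 C-allyl resacetophenone (3-allyl-2,4-dihydroxyacetophenone)
Product: 6 methyl ether (3-allyl-2-hydroxy-4-methoxyacetophenone)
Conditions: MeI (1.1 equiv), K2CO3 (1.2 equiv), acetone, rt to 40 °C
Reagents that add atoms: iodomethane CI
Why: Williamson methylation with near-stoichiometric electrophile; the chelated 2-OH is much less nucleophilic than the 4-OH, so mono-methylation at O4 is expected.

Step 4
Reactants: 6 methyl ether (3-allyl-2-hydroxy-4-methoxyacetophenone)
Product: 7 enaminone ((E)-1-(3-allyl-2-hydroxy-4-methoxyphenyl)-3-(dimethylamino)prop-2-en-1-one)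
Conditions: Me2NCH(OMe)2 (2 equiv), toluene, 100 °C
Reagents that add atoms: N,N-dimethylformamide dimethyl acetal COC(OC)N(C)C
Why: Condensation of the methyl ketone with the amide acetal (enaminone formation) supplies the future C2 as a vinylogous amide carbon; the chelated phenol is known to survive this reagent.

Step 5
Reactants: 7 enaminone ((E)-1-(3-allyl-2-hydroxy-4-methoxyphenyl)-3-(dimethylamino)prop-2-en-1-one)
Product: 9 allyl chromone (7-methoxy-8-(prop-2-enyl)-4H-chromen-4-one), via aminochromanone 8 (not isolated)
Conditions: conc. HCl, CH2Cl2, rt to 40 °C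
Reagents that add atoms: none
Why: Acid-promoted addition–elimination chromone synthesis: the phenol adds to the protonated enaminone (6-endo oxa-Michael) and dimethylamine is lost to give the pyranone; the terminal allyl group should tolerate the brief acid exposure.

Step 6
Reactants: 9 allyl chromone (7-methoxy-8-(prop-2-enyl)-4H-chromen-4-one); 10 methacrolein
Product: 11 enal ((E)-4-(7-methoxy-4-oxo-4H-chromen-8-yl)-2-methylbut-2-enal)
Conditions: 10 (8 equiv), second-generation Grubbs catalyst (H2IMes)(PCy3)Cl2Ru=CHPh (5 mol%), 1,4-benzoquinone (10 mol%), CH2Cl2, 40 °C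
Reagents that add atoms: none
Why: Olefin cross metathesis of a terminal alkene with the slowly dimerising methacrolein should give the thermodynamically preferred E-trisubstituted enal; the endocyclic, electron-poor chromone C2=C3 bond does not engage the ruthenium carbene, and benzoquinone suppresses allyl-to-propenyl migration.

Step 7
Reactants: 11 enal ((E)-4-(7-methoxy-4-oxo-4H-chromen-8-yl)-2-methylbut-2-enal)
Product: 12 allylic alcohol (8-[(E)-4-hydroxy-3-methylbut-2-enyl]-7-methoxychromone)
Conditions: NaBH4 (0.6 equiv), CeCl3·7H2O (1.0 equiv), MeOH/CH2Cl2, −40 °C; aq NH4Cl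
Reagents that add atoms: none
Why: Luche reduction gives clean 1,2-hydride delivery to the enal; the chromone carbonyl is a doubly vinylogous ester and far less electrophilic, so limited hydride at low temperature should leave ring C intact and the alkene geometry unchanged.

Step 8
Reactants: 12 allylic alcohol (8-[(E)-4-hydroxy-3-methylbut-2-enyl]-7-methoxychromone)
Product: 13 silyl ether (8-[(E)-4-(tert-butyldimethylsilyloxy)-3-methylbut-2-enyl]-7-methoxychromone)
Conditions: TBSCl (1.2 equiv), imidazole (2 equiv), CH2Cl2, 0 °C to rt
Reagents that add atoms: tert-butyldimethylsilyl chloride CC(C)(C)[Si](C)(C)Cl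
Why: Standard imidazole-mediated silylation of the only hydroxyl; this removes a potential ligand for palladium before the key step.

Step 9
Reactants: 14 4-bromocatechol (4-bromobenzene-1,2-diol)
Product: 15 bis-silyl ether (4-bromo-1,2-bis(tert-butyldimethylsilyloxy)benzene)
Conditions: TBSCl (2.3 equiv), imidazole (4.5 equiv), DMF, rt
Reagents that add atoms: tert-butyldimethylsilyl chloride CC(C)(C)[Si](C)(C)Cl
Why: Exhaustive silylation of both phenols under standard conditions; the aryl bromide is inert.

Step 10
Reactants: 15 bis-silyl ether (4-bromo-1,2-bis(tert-butyldimethylsilyloxy)benzene)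
Product: 18 arylboronic acid ([3,4-bis(tert-butyldimethylsilyloxy)phenyl]boronic acid), via aryllithium 16 (not isolated), via lithium triisopropoxyborate 17 (not isolated)
Conditions: n-BuLi (1.05 equiv), THF, −78 °C; B(OiPr)3 (1.5 equiv), −78 to 0 °C; 1 M HCl, 0 °C
Reagents that add atoms: triisopropyl borate CC(C)OB(OC(C)C)OC(C)C; water O
Why: Bromine–lithium exchange at −78 °C places lithium meta and para to the silyloxy groups, so no ortho silyl migration is available; borate trapping and brief cold acid hydrolysis should give the boronic acid with both aryl silyl ethers intact.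

Step 11
Reactants: 13 silyl ether (8-[(E)-4-(tert-butyldimethylsilyloxy)-3-methylbut-2-enyl]-7-methoxychromone); 18 arylboronic acid ([3,4-bis(tert-butyldimethylsilyloxy)phenyl]boronic acid)
Product: 19 tris-silyl (2S)-flavanone ((2S)-2-[3,4-bis(tert-butyldimethylsilyloxy)phenyl]-8-[(E)-4-(tert-butyldimethylsilyloxy)-3-methylbut-2-enyl]-7-methoxychroman-4-one)
Conditions: Pd(OCOCF3)2 (10 mol%), (R)-4-tert-butyl-2-(pyridin-2-yl)-4,5-dihydrooxazole (12 mol%), NH4PF6 (30 mol%), H2O (5 equiv), 18 (2.5 equiv), ClCH2CH2Cl, 60 °C
Reagents that add atoms: none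
Why: The aryl group passes from boron to the cationic divalent palladium centre held by the pyridine–oxazoline ligand, the chromone C2=C3 bond binds next to it, and enantiodetermining syn migratory insertion forms C2–C1′ before water protonates the C3 palladium enolate and releases the catalyst; the closest known reaction type is the palladium–pyridinooxazoline conjugate addition of arylboronic acids to chromones and cyclic enones. No ring is closed here: the pyranone is already in place and its O1–C2 bond is never broken, so the chalcone–phenoxide equilibrium that erodes oxa-Michael closures is not entered. The C2 stereocentre is set by the ligand, whose tert-butyl group shields one face of the planar enone, and the (R) antipode is expected to deliver the aryl group to the face that gives 2S. The step needs facial selectivity, 1,4- over 1,2-addition and discrimination against the side-chain alkene: carbopalladation of the polarised C2=C3 bond fixes the regiochemistry, syn addition leaves no syn β-hydrogen at C2 so flavone formation is disfavoured, and the trisubstituted, unpolarised side-chain alkene is a much poorer insertion partner. The C8 chain lies in the ring plane beside O1 and covers neither face of C2, and with every hydroxyl silylated there is no free phenol to bind palladium or open the heterocycle.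

Step 12
Reactants: 19 tris-silyl (2S)-flavanone ((2S)-2-[3,4-bis(tert-butyldimethylsilyloxy)phenyl]-8-[(E)-4-(tert-butyldimethylsilyloxy)-3-methylbut-2-enyl]-7-methoxychroman-4-one)
Product: 20 target ((2S)-2-(3,4-dihydroxyphenyl)-8-[(E)-4-hydroxy-3-methylbut-2-enyl]-7-methoxychroman-4-one)
Conditions: Bu4NF (4 equiv), AcOH (5 equiv), THF, 0 °C to rt; pH 5 buffer work-up
Reagents that add atoms: none
Why: Fluoride-induced cleavage of the three Si–O bonds; acetic acid protonates each phenoxide as it is released, so the 4′-phenoxide-driven retro-oxa-Michael opening of ring C that would racemise C2 should not be reached, and the methyl ether and E-alkene are untouched.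

**Compound list**
1 | resacetophenone (2,4-dihydroxyacetophenone) | CC(=O)c1ccc(O)cc1O | starting material
2 | allyl bromide | C=CCBr | starting material
3 | 4-allyloxy-2-hydroxyacetophenone | CC(=O)c1ccc(OCC=C)cc1O | intermediate
4 | ortho-dienone, 4-acetyl-2-allyl-3-hydroxycyclohexa-3,5-dien-1-one (formed in the flask, racemic) | CC(=O)C1=C(O)C(CC=C)C(=O)C=C1 | intermediate
5 | 3-allyl-2,4-dihydroxyacetophenone | CC(=O)c1ccc(O)c(CC=C)c1O | intermediate
6 | 3-allyl-2-hydroxy-4-methoxyacetophenone | CC(=O)c1ccc(OC)c(CC=C)c1O | intermediate
7 | (E)-1-(3-allyl-2-hydroxy-4-methoxyphenyl)-3-(dimethylamino)prop-2-en-1-one | CN(C)/C=C/C(=O)c1ccc(OC)c(CC=C)c1O | intermediate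
8 | 8-allyl-2-(dimethylamino)-7-methoxychroman-4-one (formed in the flask, racemic) | CN(C)C1CC(=O)c2ccc(OC)c(CC=C)c2O1 | intermediate
9 | 8-allyl-7-methoxy-4H-chromen-4-one | COc1ccc2c(c1CC=C)OC=CC2=O | intermediate
10 | methacrolein | C=C(C)C=O | starting material
11 | (E)-4-(7-methoxy-4-oxo-4H-chromen-8-yl)-2-methylbut-2-enal | COc1ccc2c(c1C/C=C(\C)C=O)OC=CC2=O | intermediate
12 | 8-[(E)-4-hydroxy-3-methylbut-2-enyl]-7-methoxy-4H-chromen-4-one | COc1ccc2c(c1C/C=C(\C)CO)OC=CC2=O | intermediate
13 | 8-[(E)-4-(tert-butyldimethylsilyloxy)-3-methylbut-2-enyl]-7-methoxy-4H-chromen-4-one | COc1ccc2c(c1C/C=C(\C)CO[Si](C)(C)C(C)(C)C)OC=CC2=O | intermediate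
14 | 4-bromocatechol | Oc1ccc(Br)cc1O | starting material
15 | 4-bromo-1,2-bis(tert-butyldimethylsilyloxy)benzene | CC(C)(C)[Si](C)(C)Oc1ccc(Br)cc1O[Si](C)(C)C(C)(C)C | intermediate
16 | [3,4-bis(tert-butyldimethylsilyloxy)phenyl]lithium (formed in the flask) | [Li]c1ccc(O[Si](C)(C)C(C)(C)C)c(O[Si](C)(C)C(C)(C)C)c1 | intermediate
17 | lithium [3,4-bis(tert-butyldimethylsilyloxy)phenyl]triisopropoxyborate (formed in the flask) | [Li+].CC(C)O[B-](OC(C)C)(OC(C)C)c1ccc(O[Si](C)(C)C(C)(C)C)c(O[Si](C)(C)C(C)(C)C)c1 | intermediate
18 | [3,4-bis(tert-butyldimethylsilyloxy)phenyl]boronic acid | OB(O)c1ccc(O[Si](C)(C)C(C)(C)C)c(O[Si](C)(C)C(C)(C)C)c1 | intermediate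
19 | (2S)-2-[3,4-bis(tert-butyldimethylsilyloxy)phenyl]-8-[(E)-4-(tert-butyldimethylsilyloxy)-3-methylbut-2-enyl]-7-methoxychroman-4-one | COc1ccc2c(c1C/C=C(\C)CO[Si](C)(C)C(C)(C)C)O[C@H](c1ccc(O[Si](C)(C)C(C)(C)C)c(O[Si](C)(C)C(C)(C)C)c1)CC2=O | intermediate
20 | (2S)-2-(3,4-dihydroxyphenyl)-8-[(E)-4-hydroxy-3-methylbut-2-enyl]-7-methoxychroman-4-one | COc1ccc2c(c1C/C=C(\C)CO)O[C@H](c1ccc(O)c(O)c1)CC2=O | target

**Step count**
Total: 12 steps. Longest linear sequence: 10 steps (steps 1–8, 11, 12); the boronic acid branch is 2 steps (9, 10).

**Steps most likely to fail, with fallbacks**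

Step 11. Insertion into the electron-rich 7-methoxychromone may be sluggish, so protodeboronation of the electron-rich boronic acid could outrun coupling, and facial selectivity may be poor. Fallback, setting out from 13 and 18: run the arylation without a chiral ligand under the more active cationic system Pd(OCOCF3)2/2,2′-bipyridine in wet 1,2-dichloroethane at 60 °C. This should give the racemic tris-silyl flavanone F1. The enantiomers are then separated on a preparative polysaccharide-carbamate chiral stationary phase, the unwanted (2R) antipode F2 is set aside, and the route is rejoined at 19.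

Step 6. The allyl group may migrate into conjugation with ring A, turnover with the electron-poor methacrolein may be low, or the alkene geometry may be mixed. Fallback, setting out from 9: cross metathesis with excess 2-methylbut-2-ene (same ruthenium catalyst, CH2Cl2, 40 °C) should give the prenyl chromone F3. Catalytic SeO2 with t-BuOOH in CH2Cl2 at rt then oxidises the methyl group trans to the chain (ene reaction followed by [2,3]-sigmatropic shift), so the E-allylic alcohol is obtained directly and the route is rejoined at 12. Any enal 11 formed by over-oxidation is returned to 12 by step 7.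

Step 12. Ring C may open and C2 may racemise while the 4′-phenoxide is transiently free, or the aryl silyl ethers may cleave incompletely. Fallback, setting out from 14: protect the catechol with MOMCl/i-Pr2NEt in CH2Cl2 as the bis(methoxymethyl) ether F4. Bromine–lithium exchange (n-BuLi, THF, −78 °C) gives the aryllithium F5, B(OiPr)3 converts it into the lithium borate F6, and aq NH4Cl hydrolysis releases the boronic acid F7. Coupling of F7 with 13 under the conditions of step 11 should give the bis-MOM mono-silyl flavanone F8. HCl in MeOH/THF at rt to 40 °C then removes both acetals and the allylic silyl ether in one acidic operation, in which no phenoxide is formed, and the route is rejoined at 20.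

**Further compounds**
F1 | step 11 | racemic 2-[3,4-bis(tert-butyldimethylsilyloxy)phenyl]-8-[(E)-4-(tert-butyldimethylsilyloxy)-3-methylbut-2-enyl]-7-methoxychroman-4-one | COc1ccc2c(c1C/C=C(\C)CO[Si](C)(C)C(C)(C)C)OC(c1ccc(O[Si](C)(C)C(C)(C)C)c(O[Si](C)(C)C(C)(C)C)c1)CC2=O
F2 | step 11 | (2R)-2-[3,4-bis(tert-butyldimethylsilyloxy)phenyl]-8-[(E)-4-(tert-butyldimethylsilyloxy)-3-methylbut-2-enyl]-7-methoxychroman-4-one | COc1ccc2c(c1C/C=C(\C)CO[Si](C)(C)C(C)(C)C)O[C@@H](c1ccc(O[Si](C)(C)C(C)(C)C)c(O[Si](C)(C)C(C)(C)C)c1)CC2=O
F3 | step 6 | 7-methoxy-8-(3-methylbut-2-enyl)-4H-chromen-4-one | COc1ccc2c(c1CC=C(C)C)OC=CC2=O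
F4 | step 12 | 4-bromo-1,2-bis(methoxymethoxy)benzene | COCOc1ccc(Br)cc1OCOC
F5 | step 12 | [3,4-bis(methoxymethoxy)phenyl]lithium | [Li]c1ccc(OCOC)c(OCOC)c1
F6 | step 12 | lithium [3,4-bis(methoxymethoxy)phenyl]triisopropoxyborate | [Li+].CC(C)O[B-](OC(C)C)(OC(C)C)c1ccc(OCOC)c(OCOC)c1
F7 | step 12 | [3,4-bis(methoxymethoxy)phenyl]boronic acid | COCOc1ccc(B(O)O)cc1OCOC
F8 | step 12 | (2S)-2-[3,4-bis(methoxymethoxy)phenyl]-8-[(E)-4-(tert-butyldimethylsilyloxy)-3-methylbut-2-enyl]-7-methoxychroman-4-one | COc1ccc2c(c1C/C=C(\C)CO[Si](C)(C)C(C)(C)C)O[C@H](c1ccc(OCOC)c(OCOC)c1)CC2=O
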